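**Retrosynthetic overview** (oxolane numbered as in the target: O1, C2 benzyl, C3 OH, C4 CH2OH, C5 aryl)
1. Target 21 comes from 4,5-dihydrofuran ester 16 by hydrogenation of C4=C5 from the face opposite the cis C2-benzyl/C3-silyloxy pair, base epimerisation at C4, ester reduction and deprotection.
2. The oxolane is cut at O1–C2 and C3–C4: a one-pot Mukaiyama aldol / 5-exo-tet O-alkylation (a silyl-capped interrupted Feist–Bénary annulation) joins enol silane 10 and (R)-α-chloroaldehyde 14.
3. Enabling feature: O1–C5(aryl)–C4–CH2OH of the oxolane is a reduced aroylacetate (C5 = ketone carbon, CH2OH = ester carbon), an O,C-bis-nucleophile; C3(OH)–C2(O1) is the carbonyl/α-halide pair of a 2-chloro-3-arylpropanal.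
4. The cis-dihydrobenzofuran comes from enantioselective rhodium-carbenoid insertion into the benzylic ether C–H of aryldiazoacetate 5; its bromide is then turned into the β-ketoester by carbonylative malonate coupling.
5. Ring order: dihydrobenzofuran ring, then the oxolane ring (as a 4,5-dihydrofuran), then its saturation.

Key step: step 12

Remark: the target is read as a 2,3-cis (2R,3R) dihydrobenzofuran and a (2S,3S,4S,5S) oxolane (2,3-cis, 3,4-trans, 4,5-trans); the sense of induction of Rh2(S-PTTL)4 and of the (5R)-imidazolidinone is assumed by analogy with close substrates, and the mirror-image catalyst would be used otherwise.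

Abbreviations: ArBn = 4-(benzyloxy)-3-methoxyphenyl; TBS = tert-butyldimethylsilyl; DBF = (2R,3R)-2-ArBn-3-{[(TBS)oxy]methyl}-7-methoxy-2,3-dihydro-1-benzofuran-5-yl (2-aryl and 3-CH2O cis).

**Route**

Step 1
Reactants: 1 4-bromo-2-methoxyphenol
Product: 2 4-bromo-2-iodo-6-methoxyphenol
Conditions: NIS, CF3CO2H (cat.), MeCN, 0 °C to rt
Reagents that add atoms: N-iodosuccinimide, O=C1CCC(=O)N1I
Why: Electrophilic aromatic iodination should go ortho to the phenol OH, the only strongly activated free position since para is blocked by bromine.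

Step 2
Reactants: 2 4-bromo-2-iodo-6-methoxyphenol; 3 [4-(benzyloxy)-3-methoxyphenyl]methanol
Product: 4 1-(benzyloxy)-4-[(4-bromo-2-iodo-6-methoxyphenoxy)methyl]-2-methoxybenzene
Conditions: PPh3, DIAD, THF, 0 °C to rt
Reagents that add atoms: none
Why: Mitsunobu etherification of an acidic phenol with a primary benzylic alcohol should give the aryl benzyl ether without a separate halide.

Step 3
Reactants: 4 aryl benzyl ether
Product: 5 methyl 2-{5-bromo-3-methoxy-2-[(ArBn)methoxy]phenyl}-2-diazoacetate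
Conditions: methyl diazoacetate, Pd(PPh3)4 (5 mol%), Et3N, n-Bu4NBr, MeCN, 45 °C
Reagents that add atoms: methyl diazoacetate, COC(=O)C=[N+]=[N-]
Why: Palladium-catalysed cross-coupling of an aryl iodide with the C–H of a diazoacetate keeps the diazo group and should be selective for C–I over C–Br.

Step 4
Reactants: 5 aryldiazoacetate
Product: 6 methyl (2R,3S)-2-ArBn-5-bromo-7-methoxy-2,3-dihydro-1-benzofuran-3-carboxylate (2,3-cis)
Conditions: Rh2(S-PTTL)4 (1 mol%), toluene, −60 °C
Reagents that add atoms: none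
Why: Intramolecular 1,5 C–H insertion of the rhodium carbenoid into the activated benzylic ether C–H closes the dihydrobenzofuran; the chiral carboxylate catalyst should set both centres and deliver the kinetic cis isomer.

Step 5
Reactants: 6 cis ester
Product: 7 [(2R,3R)-2-ArBn-5-bromo-7-methoxy-2,3-dihydro-1-benzofuran-3-yl]methanol (2,3-cis)
Conditions: i-Bu2AlH (3 equiv), CH2Cl2, −78 to −20 °C; aq. potassium sodium tartrate
Reagents that add atoms: none
Why: Hydride reduction of the ester under non-basic conditions should leave the epimerisable C3 centre and the aryl bromide untouched.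

Step 6
Reactants: 7 cis alcohol
Product: 8 (2R,3R)-2-ArBn-5-bromo-3-{[(TBS)oxy]methyl}-7-methoxy-2,3-dihydro-1-benzofuran (DBF–Br)
Conditions: TBSCl, imidazole, DMF, rt
Reagents that add atoms: tert-butyldimethylsilyl chloride, CC(C)(C)[Si](C)(C)Cl
Why: Standard silylation of a primary alcohol.

Step 7
Reactants: 8 DBF–Br
Product: 9 methyl 3-(DBF)-3-oxopropanoate
Conditions: potassium methyl malonate, CO (1 atm), Pd(dba)2, Xantphos, MgCl2, Et3N, THF, 80 °C; then aq. citric acid
Reagents that add atoms: carbon monoxide, [C-]#[O+]; potassium methyl malonate, COC(=O)CC(=O)[O-].[K+]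
Why: Palladium-catalysed carbonylative coupling of an aryl bromide with a malonate half-ester (acyl-palladium captured by the magnesium enolate, then decarboxylation) should give the aryl β-ketoester directly.

Step 8
Reactants: 9 β-ketoester
Product: 10 methyl (2Z)-3-(DBF)-3-[(TBS)oxy]prop-2-enoate
Conditions: TBSOTf, Et3N, CH2Cl2, 0 °C
Reagents that add atoms: tert-butyldimethylsilyl trifluoromethanesulfonate, CC(C)(C)[Si](C)(C)OS(=O)(=O)C(F)(F)F
Why: O-silylation of the chelated enol of a β-ketoester should give the (Z)-3-silyloxyacrylate.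

Step 9
Reactants: 11 4-(3-hydroxypropyl)-2-methoxyphenol
Product: 12 3-ArBn-propan-1-ol
Conditions: BnBr, K2CO3, acetone, reflux
Reagents that add atoms: benzyl bromide, BrCc1ccccc1
Why: Williamson etherification under carbonate conditions alkylates only the phenol.

Step 10
Reactants: 12 3-ArBn-propan-1-ol
Product: 13 3-ArBn-propanal
Conditions: TEMPO (10 mol%), PhI(OAc)2, CH2Cl2, rt
Reagents that add atoms: none
Why: Oxoammonium-mediated oxidation stops at the aldehyde and tolerates the electron-rich arene.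

Step 11
Reactants: 13 3-ArBn-propanal
Product: 14 (2R)-3-ArBn-2-chloropropanal
Conditions: (5R)-5-benzyl-2,2,3-trimethylimidazolidin-4-one trifluoroacetate (20 mol%), 2,3,4,5,6,6-hexachlorocyclohexa-2,4-dien-1-one, acetone, −30 °C; used at once without chromatography
Reagents that add atoms: 2,3,4,5,6,6-hexachlorocyclohexa-2,4-dien-1-one, O=C1C(Cl)=C(Cl)C(Cl)=C(Cl)C1(Cl)Cl
Why: Enamine-catalysed enantioselective α-chlorination of an aldehyde; the imidazolidinone shields one enamine face and so sets C2.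

Step 12
Reactants: 10 enol silane; 14 (2R)-α-chloroaldehyde
Product: 16 methyl (4S,5S)-5-(ArBn-methyl)-2-(DBF)-4-[(TBS)oxy]-4,5-dihydrofuran-3-carboxylate (benzyl and silyloxy cis), via silyl aldol adduct 15 (not isolated)
Conditions: HNTf2 (2 mol%), CH2Cl2, −78 °C; then Cs2CO3, MeCN, −78 to 40 °C
Reagents that add atoms: none
Why: Catalytic HNTf2 turns a little of 10 into TBSNTf2, which activates the aldehyde of 14; the α-carbon of the enol silane (future C4) adds through an open transition state to the carbonyl (future C3) anti to the C–Cl dipole (Cornforth/polar Felkin–Anh control from C2), and silyl transfer to the new alkoxide gives the 2,3-anti chlorohydrin 15 as its silyl ether, which can neither revert by retro-aldol nor close to an epoxide. Cs2CO3 then forms the 1,3-dicarbonyl enolate, whose ketone oxygen (future O1) displaces the secondary chloride at C2 with inversion (R to S), which places benzyl and silyloxy cis. The closest known reaction types are the Mukaiyama aldol addition and the interrupted Feist–Bénary annulation of 1,3-dicarbonyl compounds with α-halo carbonyl compounds (aldol, then enolate O-alkylation). The only ring closed is the 4,5-dihydrofuran, by 5-exo-tet attack of the enolate oxygen; C-alkylation would need a three-membered ring and attack by the ester oxygen would give a less stabilised ketene acetal. C3 is set by 1,2-induction from C2, C2 is carried over stereospecifically from the α-chlorination, and the transient centre at C4 is erased in the enolate. The step needs carbonyl addition before any substitution or enolisation of 14, which the base-free Lewis-acid stage at −78 °C should secure, and kinetic facial selectivity, which the silyl cap preserves.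

Step 13
Reactants: 16 dihydrofuran ester
Product: 17 methyl (2S,3S,4S,5S)-5-(ArBn-methyl)-2-(DBF)-4-[(TBS)oxy]oxolane-3-carboxylate (all four substituents cis)
Conditions: H2 (4 atm), 5% Rh/Al2O3, EtOAc, rt
Reagents that add atoms: none
Why: Heterogeneous syn-hydrogenation of the tetrasubstituted β-alkoxyacrylate should occur from the face opposite the cis benzyl and silyloxy groups, which sets C5 (and C4 provisionally); rhodium on alumina should spare the benzyl ethers and the benzylic C–O bonds, as in the hydrogenation of aryl furan- and dihydrofuran-carboxylates to all-cis oxolanes.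

Step 14
Reactants: 17 all-cis ester
Product: 18 methyl (2S,3R,4S,5S)-5-(ArBn-methyl)-2-(DBF)-4-[(TBS)oxy]oxolane-3-carboxylate (ester trans to both neighbours)
Conditions: NaOMe (0.3 equiv), MeOH/THF, 0 °C to rt
Reagents that add atoms: none
Why: Thermodynamic epimerisation through the ester enolate relieves two cis-1,2 interactions at once and should place the ester trans to both the C3 silyloxy and the C5 aryl group.

Step 15
Reactants: 18 trans ester
Product: 19 [(2S,3R,4S,5S)-5-(ArBn-methyl)-2-(DBF)-4-[(TBS)oxy]oxolan-3-yl]methanol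
Conditions: LiAlH4, THF, −20 to 0 °C
Reagents that add atoms: none
Why: Hydride reduction of the ester to the primary alcohol does not touch the now fixed C4 centre, the silyl ethers or the benzyl ethers.

Step 16
Reactants: 19 bis-silyl ether
Product: 20 (2S,3S,4S,5S)-2-(ArBn-methyl)-5-[(2R,3R)-2-ArBn-3-(hydroxymethyl)-7-methoxy-2,3-dihydro-1-benzofuran-5-yl]-4-(hydroxymethyl)oxolan-3-ol
Conditions: n-Bu4NF, AcOH, THF, rt
Reagents that add atoms: none
Why: Buffered fluoride desilylation removes both silyl ethers under nearly neutral conditions that do not threaten the cis-dihydrobenzofuran.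

Step 17
Reactants: 20 bis-benzyl ether
Product: 21 (2S,3S,4S,5S)-2-(4-hydroxy-3-methoxybenzyl)-5-[(2R,3R)-2-(4-hydroxy-3-methoxyphenyl)-3-(hydroxymethyl)-7-methoxy-2,3-dihydro-1-benzofuran-5-yl]-4-(hydroxymethyl)oxolan-3-ol
Conditions: H2 (1 atm), 10% Pd/C, EtOAc/EtOH, rt, stopped at full conversion
Reagents that add atoms: none
Why: Neutral hydrogenolysis cleaves aryl benzyl ethers much faster than the cyclic benzylic C–O bonds and avoids acid or base, which could open the cis-dihydrobenzofuran.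

**Compound list**
1 | 4-bromo-2-methoxyphenol | COc1cc(Br)ccc1O | starting material
2 | 4-bromo-2-iodo-6-methoxyphenol | COc1cc(Br)cc(I)c1O | intermediate
3 | [4-(benzyloxy)-3-methoxyphenyl]methanol | COc1cc(CO)ccc1OCc1ccccc1 | starting material
4 | 1-(benzyloxy)-4-[(4-bromo-2-iodo-6-methoxyphenoxy)methyl]-2-methoxybenzene | COc1cc(COc2c(I)cc(Br)cc2OC)ccc1OCc1ccccc1 | intermediate
5 | methyl 2-{5-bromo-3-methoxy-2-[(ArBn)methoxy]phenyl}-2-diazoacetate | COC(=O)C(=[N+]=[N-])c1cc(Br)cc(OC)c1OCc1ccc(OCc2ccccc2)c(OC)c1 | intermediate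
6 | methyl (2R,3S)-2-ArBn-5-bromo-7-methoxy-2,3-dihydro-1-benzofuran-3-carboxylate (cis) | Brc1cc(OC)c2c(c1)[C@H](C(=O)OC)[C@H](c1ccc(OCc3ccccc3)c(OC)c1)O2 | intermediate
7 | [(2R,3R)-2-ArBn-5-bromo-7-methoxy-2,3-dihydro-1-benzofuran-3-yl]methanol (cis) | Brc1cc(OC)c2c(c1)[C@H](CO)[C@H](c1ccc(OCc3ccccc3)c(OC)c1)O2 | intermediate
8 | (2R,3R)-2-ArBn-5-bromo-3-{[(TBS)oxy]methyl}-7-methoxy-2,3-dihydro-1-benzofuran (DBF–Br) | Brc1cc(OC)c2c(c1)[C@H](CO[Si](C)(C)C(C)(C)C)[C@H](c1ccc(OCc3ccccc3)c(OC)c1)O2 | intermediate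
9 | methyl 3-(DBF)-3-oxopropanoate | COC(=O)CC(=O)c1cc(OC)c2c(c1)[C@H](CO[Si](C)(C)C(C)(C)C)[C@H](c1ccc(OCc3ccccc3)c(OC)c1)O2 | intermediate
10 | methyl (2Z)-3-(DBF)-3-[(TBS)oxy]prop-2-enoate | COC(=O)/C=C(\O[Si](C)(C)C(C)(C)C)c1cc(OC)c2c(c1)[C@H](CO[Si](C)(C)C(C)(C)C)[C@H](c1ccc(OCc3ccccc3)c(OC)c1)O2 | intermediate
11 | 4-(3-hydroxypropyl)-2-methoxyphenol | COc1cc(CCCO)ccc1O | starting material
12 | 3-ArBn-propan-1-ol | COc1cc(CCCO)ccc1OCc1ccccc1 | intermediate
13 | 3-ArBn-propanal | COc1cc(CCC=O)ccc1OCc1ccccc1 | intermediate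
14 | (2R)-3-ArBn-2-chloropropanal | O=C[C@H](Cl)Cc1ccc(OCc2ccccc2)c(OC)c1 | intermediate
15 | methyl (3S,4R)-5-ArBn-4-chloro-2-[(DBF)carbonyl]-3-[(TBS)oxy]pentanoate (C2 epimers; 3,4-anti) | COC(=O)C(C(=O)c1cc(OC)c2c(c1)[C@H](CO[Si](C)(C)C(C)(C)C)[C@H](c1ccc(OCc3ccccc3)c(OC)c1)O2)[C@H](O[Si](C)(C)C(C)(C)C)[C@H](Cl)Cc1ccc(OCc2ccccc2)c(OC)c1 | intermediate (not isolated)
16 | methyl (4S,5S)-5-(ArBn-methyl)-2-(DBF)-4-[(TBS)oxy]-4,5-dihydrofuran-3-carboxylate | COc1cc(C[C@@H]2OC(c3cc(OC)c4c(c3)[C@H](CO[Si](C)(C)C(C)(C)C)[C@H](c3ccc(OCc5ccccc5)c(OC)c3)O4)=C(C(=O)OC)[C@@H]2O[Si](C)(C)C(C)(C)C)ccc1OCc1ccccc1 | intermediate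
17 | methyl (2S,3S,4S,5S)-5-(ArBn-methyl)-2-(DBF)-4-[(TBS)oxy]oxolane-3-carboxylate (all-cis) | COc1cc(C[C@@H]2O[C@H](c3cc(OC)c4c(c3)[C@H](CO[Si](C)(C)C(C)(C)C)[C@H](c3ccc(OCc5ccccc5)c(OC)c3)O4)[C@H](C(=O)OC)[C@@H]2O[Si](C)(C)C(C)(C)C)ccc1OCc1ccccc1 | intermediate
18 | methyl (2S,3R,4S,5S)-5-(ArBn-methyl)-2-(DBF)-4-[(TBS)oxy]oxolane-3-carboxylate | COc1cc(C[C@@H]2O[C@H](c3cc(OC)c4c(c3)[C@H](CO[Si](C)(C)C(C)(C)C)[C@H](c3ccc(OCc5ccccc5)c(OC)c3)O4)[C@@H](C(=O)OC)[C@@H]2O[Si](C)(C)C(C)(C)C)ccc1OCc1ccccc1 | intermediate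
19 | [(2S,3R,4S,5S)-5-(ArBn-methyl)-2-(DBF)-4-[(TBS)oxy]oxolan-3-yl]methanol | COc1cc(C[C@@H]2O[C@H](c3cc(OC)c4c(c3)[C@H](CO[Si](C)(C)C(C)(C)C)[C@H](c3ccc(OCc5ccccc5)c(OC)c3)O4)[C@@H](CO)[C@@H]2O[Si](C)(C)C(C)(C)C)ccc1OCc1ccccc1 | intermediate
20 | (2S,3S,4S,5S)-2-(ArBn-methyl)-5-[(2R,3R)-2-ArBn-3-(hydroxymethyl)-7-methoxy-2,3-dihydro-1-benzofuran-5-yl]-4-(hydroxymethyl)oxolan-3-ol | COc1cc(C[C@@H]2O[C@H](c3cc(OC)c4c(c3)[C@H](CO)[C@H](c3ccc(OCc5ccccc5)c(OC)c3)O4)[C@@H](CO)[C@@H]2O)ccc1OCc1ccccc1 | intermediate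
21 | (2S,3S,4S,5S)-2-(4-hydroxy-3-methoxybenzyl)-5-[(2R,3R)-2-(4-hydroxy-3-methoxyphenyl)-3-(hydroxymethyl)-7-methoxy-2,3-dihydro-1-benzofuran-5-yl]-4-(hydroxymethyl)oxolan-3-ol | COc1cc(C[C@@H]2O[C@H](c3cc(OC)c4c(c3)[C@H](CO)[C@H](c3ccc(O)c(OC)c3)O4)[C@@H](CO)[C@@H]2O)ccc1O | target

**Step count:** 17 steps in total; longest linear sequence 14 steps (steps 1–8 and 12–17).

**Steps most likely to fail**

Step 12 (key annulation). The push–pull enol silane may add too slowly. Facial selectivity on the aldehyde may erode. In the base stage the enolate may lose silanolate (E1cB) or the chloride may be lost by E2. The silyl Lewis acid may also ionise the benzylic C–O bond of the cis-dihydrobenzofuran and epimerise it.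
Fallback, setting out from 8 and 14 and returning at 20:
- Bromine–lithium exchange on 8 (t-BuLi, THF, −78 °C) and acylation with N-methoxy-N-methyl-3-[(TBS)oxy]propanamide should give 3-[(TBS)oxy]-1-(DBF)propan-1-one F1.
- Its (Z)-boron enolate (n-Bu2BOTf, i-Pr2NEt, CH2Cl2, −78 °C) should add to 14 in a syn aldol, anti to the chloride, to give the keto chlorohydrin (2S,3S,4R)-5-ArBn-4-chloro-3-hydroxy-2-{[(TBS)oxy]methyl}-1-(DBF)pentan-1-one F2.
- Hydroxyl-directed reduction with Me4NBH(OAc)3 (MeCN/AcOH, −20 °C) should give the 1,3-anti diol (1S,2R,3S,4R)-5-ArBn-4-chloro-2-{[(TBS)oxy]methyl}-1-(DBF)pentane-1,3-diol F3.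
- AgOTf/Ag2O (THF, rt) should close the ring by invertive 5-exo-tet displacement of chloride by the C5 hydroxyl to give (2S,3S,4S,5S)-2-(ArBn-methyl)-5-(DBF)-4-{[(TBS)oxy]methyl}oxolan-3-ol F4.
- n-Bu4NF/AcOH then gives 20.

Step 13 (hydrogenation). The tetrasubstituted alkene may take up hydrogen too slowly. Forcing conditions may hydrogenolyse benzyl ethers or benzylic C–O bonds, and the face preference may be incomplete.
Fallback, setting out from 16 and returning at 18: dissolving-metal conjugate reduction with Mg turnings in MeOH (0 °C to rt), as used to turn 2-arylbenzofuran-3-carboxylates into trans-dihydro esters. Protonation at C5 should occur from the open face and the Mg(OMe)2 formed should equilibrate C4, so 18 is reached directly and step 14 is skipped.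

Step 3 (diazo cross-coupling). The diazo ester may decompose through palladium carbene pathways, and the ortho-alkoxy iodide may couple slowly.
Fallback, setting out from 4 and returning at 5: palladium-catalysed coupling of the iodide with the Reformatsky reagent BrZnCH2CO2Me (Pd(dba)2, Q-Phos, THF, rt) should give methyl 2-{5-bromo-3-methoxy-2-[(ArBn)methoxy]phenyl}acetate F5. Diazo transfer (4-acetamidobenzenesulfonyl azide, DBU, MeCN, 0 °C to rt) then gives 5.

**Further compounds**
F1 | step 12 | 3-[(TBS)oxy]-1-(DBF)propan-1-one | O=C(CCO[Si](C)(C)C(C)(C)C)c1cc(OC)c2c(c1)[C@H](CO[Si](C)(C)C(C)(C)C)[C@H](c1ccc(OCc3ccccc3)c(OC)c1)O2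
F2 | step 12 | (2S,3S,4R)-5-ArBn-4-chloro-3-hydroxy-2-{[(TBS)oxy]methyl}-1-(DBF)pentan-1-one | O=C(c1cc(OC)c2c(c1)[C@H](CO[Si](C)(C)C(C)(C)C)[C@H](c1ccc(OCc3ccccc3)c(OC)c1)O2)[C@@H](CO[Si](C)(C)C(C)(C)C)[C@H](O)[C@H](Cl)Cc1ccc(OCc2ccccc2)c(OC)c1
F3 | step 12 | (1S,2R,3S,4R)-5-ArBn-4-chloro-2-{[(TBS)oxy]methyl}-1-(DBF)pentane-1,3-diol | O[C@H](c1cc(OC)c2c(c1)[C@H](CO[Si](C)(C)C(C)(C)C)[C@H](c1ccc(OCc3ccccc3)c(OC)c1)O2)[C@@H](CO[Si](C)(C)C(C)(C)C)[C@H](O)[C@H](Cl)Cc1ccc(OCc2ccccc2)c(OC)c1
F4 | step 12 | (2S,3S,4S,5S)-2-(ArBn-methyl)-5-(DBF)-4-{[(TBS)oxy]methyl}oxolan-3-ol | COc1cc(C[C@@H]2O[C@H](c3cc(OC)c4c(c3)[C@H](CO[Si](C)(C)C(C)(C)C)[C@H](c3ccc(OCc5ccccc5)c(OC)c3)O4)[C@@H](CO[Si](C)(C)C(C)(C)C)[C@@H]2O)ccc1OCc1ccccc1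
F5 | step 3 | methyl 2-{5-bromo-3-methoxy-2-[(ArBn)methoxy]phenyl}acetate | COC(=O)Cc1cc(Br)cc(OC)c1OCc1ccc(OCc2ccccc2)c(OC)c1
F0 | step 13 | none | none
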